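## Retrosynthetic overview

1. Target ⇒ BBr3 O-demethylation; C-4 OH ⇒ C-4 Br (Pd-catalysed hydroxylation); C-6 benzofuranyl ⇒ site-selective Suzuki coupling on a trans-4,6-dibromo-2,3-diaryl-2,3-dihydrobenzofuran, with the benzofuran bought ready-made as its 2-boronic acid.
2. Dihydrofuran ring (O1–C2 bond, the last ring bond made) ⇒ acid-induced, trans-selective closure of the benzylic carbinol from 4-methoxyphenylmagnesium bromide and a 3-aryl lactol; lactol ⇒ ozonolysis of an ortho-(1-arylbut-2-enyl)phenol.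
3. Key step: the C3–C3a bond and the C-3 stereocentre ⇒ aromatic Claisen [3,3]-sigmatropic rearrangement of an (S,E)-1-methyl-3-arylallyl 3,5-dibromophenyl ether with 1,3-chirality transfer; C-3 then controls C-2.
4. The ether ⇒ cross-metathesis with 3,5-dimethoxystyrene and Mitsunobu inversion of (R)-but-3-en-2-ol with 3,5-dibromophenol; this bought carbinol is the only source of chirality.
5. Ring order: all benzene rings and the benzofuran are purchased; only the dihydrofuran ring is built (C3–C3a in step 3, O1–C2 in step 5).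

Assumption: the target is the (2S,3S)-trans isomer encoded in the SMILES, and (R)-but-3-en-2-ol (≥98% ee), 3,5-dimethoxystyrene, 4-methoxyphenylmagnesium bromide solution and (6-methoxy-1-benzofuran-2-yl)boronic acid are treated as catalogue items.

Dihydrobenzofuran numbering used below: O1, C2, C3, C3a, C4–C7, C7a.

## Route

Step 1
Reactants: 1 (R)-but-3-en-2-ol; 2 3,5-dibromophenol
Product: 3 1,3-dibromo-5-{[(2S)-but-3-en-2-yl]oxy}benzene
Conditions: PPh3, DIAD, THF, 0 °C → rt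
Reagents that add atoms: none
Why: Mitsunobu etherification, in which the acidic phenol displaces the alkoxyphosphonium ion by SN2 with inversion, so the bought (R)-carbinol becomes the (S)-aryl ether; the minor achiral linear crotyl ether from SN2′ attack is removed by chromatography.

Step 2
Reactants: 3 1,3-dibromo-5-{[(2S)-but-3-en-2-yl]oxy}benzene; 4 3,5-dimethoxystyrene
Product: 5 1,3-dibromo-5-{[(2S,3E)-4-(3,5-dimethoxyphenyl)but-3-en-2-yl]oxy}benzene
Conditions: second-generation Grubbs catalyst (5 mol%), 1,4-benzoquinone (10 mol%), CH2Cl2, 40 °C, 2.5 equiv of 4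
Reagents that add atoms: none
Why: Olefin cross-metathesis between a rapidly dimerising styrene and a slowly dimerising branched allylic ether gives the (E)-cross product selectively and leaves the C–O stereocentre untouched.

Step 3
Reactants: 5 1,3-dibromo-5-{[(2S,3E)-4-(3,5-dimethoxyphenyl)but-3-en-2-yl]oxy}benzene
Product: 7 3,5-dibromo-2-[(1S,2E)-1-(3,5-dimethoxyphenyl)but-2-en-1-yl]phenol, via ortho-dienone 6 (not isolated)
Conditions: PhNEt2, 190 °C, sealed tube, under argon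
Reagents that add atoms: none
Why: Aromatic Claisen [3,3]-sigmatropic rearrangement through a chair transition state with the methyl group pseudo-equatorial forms the new C–C bond suprafacially at either of the two equivalent ortho carbons, so the (S)-carbinol centre is exchanged for the (S)-benzylic centre (future C-3) and an (E)-propenyl group before the dienone tautomerises; the few percent of (Z)-alkene, which carries the opposite configuration, is removed on AgNO3-impregnated silica.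

Step 4
Reactants: 7 3,5-dibromo-2-[(1S,2E)-1-(3,5-dimethoxyphenyl)but-2-en-1-yl]phenol
Product: 10 (3S)-4,6-dibromo-3-(3,5-dimethoxyphenyl)-2,3-dihydro-1-benzofuran-2-ol (both C-2 epimers), via ozonide 8 (not isolated), via hydroxy aldehyde 9 (not isolated)
Conditions: O3, CH2Cl2, −78 °C; then Me2S, −78 °C → rt; crude product used directly
Reagents that add atoms: ozone, [O-][O+]=O
Why: Ozonolysis with reductive work-up cleaves the only alkene, and the freed diaryl acetaldehyde is trapped at once by the neighbouring phenol as a five-membered lactol, which masks the enolisable aldehyde and so protects the C-3 stereocentre under base-free conditions.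

Step 5
Reactants: 10 (3S)-4,6-dibromo-3-(3,5-dimethoxyphenyl)-2,3-dihydro-1-benzofuran-2-ol; 11 4-methoxyphenylmagnesium bromide
Product: 13 (2S,3S)-4,6-dibromo-3-(3,5-dimethoxyphenyl)-2-(4-methoxyphenyl)-2,3-dihydro-1-benzofuran, via diol 12 (not isolated)
Conditions: 11 (3.5 equiv), LaCl3·2LiCl (1 equiv), THF, −78 → 0 °C; aq. NH4Cl work-up; then CF3CO2H (5 equiv), CH2Cl2, 0 °C
Reagents that add atoms: none
Why: Grignard 1,2-addition to the aldehyde in equilibrium with the lactol (LaCl3·2LiCl suppresses enolisation) gives a 4-methoxybenzylic carbinol, whose acid ionisation to a quinone-methide-like cation is followed by 5-exo capture by the phenol anti to the C-3 aryl group, so the fixed (3S) centre sets (2S) and the trans ring is also the thermodynamic product.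

Step 6
Reactants: 13 (2S,3S)-4,6-dibromo-3-(3,5-dimethoxyphenyl)-2-(4-methoxyphenyl)-2,3-dihydro-1-benzofuran; 14 (6-methoxy-1-benzofuran-2-yl)boronic acid
Product: 15 (2S,3S)-4-bromo-3-(3,5-dimethoxyphenyl)-6-(6-methoxy-1-benzofuran-2-yl)-2-(4-methoxyphenyl)-2,3-dihydro-1-benzofuran
Conditions: Pd(PPh3)4 (5 mol%), K2CO3, 1,4-dioxane/H2O (4:1), 70 °C, 1.1 equiv of 14
Reagents that add atoms: none
Why: Suzuki–Miyaura coupling in which oxidative addition is much faster at the C-6 bromide, flanked by two hydrogens, than at the C-4 bromide wedged against the C-3 aryl group, so one equivalent of boronic acid couples at C-6 and the stereocentres are not involved.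

Step 7
Reactants: 15 (2S,3S)-4-bromo-3-(3,5-dimethoxyphenyl)-6-(6-methoxy-1-benzofuran-2-yl)-2-(4-methoxyphenyl)-2,3-dihydro-1-benzofuran
Product: 16 (2S,3S)-3-(3,5-dimethoxyphenyl)-6-(6-methoxy-1-benzofuran-2-yl)-2-(4-methoxyphenyl)-2,3-dihydro-1-benzofuran-4-ol
Conditions: Pd2(dba)3 (2 mol%), tBuXPhos (8 mol%), KOH, 1,4-dioxane/H2O (1:1), 100 °C; then aq. HCl
Reagents that add atoms: potassium hydroxide, [K+].[OH-]
Why: Buchwald-type palladium-catalysed hydroxylation of the remaining aryl bromide, where the bulky biaryl phosphine tolerates the ortho substituent and promotes C–O reductive elimination, while the ethers, the benzofuran and the non-acidic trans stereocentres are inert to aqueous KOH.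

Step 8
Reactants: 16 (2S,3S)-3-(3,5-dimethoxyphenyl)-6-(6-methoxy-1-benzofuran-2-yl)-2-(4-methoxyphenyl)-2,3-dihydro-1-benzofuran-4-ol
Product: 17 5-[(2S,3S)-4-hydroxy-6-(6-hydroxy-1-benzofuran-2-yl)-2-(4-hydroxyphenyl)-2,3-dihydro-1-benzofuran-3-yl]benzene-1,3-diol (CNP0112262.1)
Conditions: BBr3 (10 equiv), CH2Cl2, −78 °C → rt; then MeOH, H2O
Reagents that add atoms: none
Why: Lewis-acid O-demethylation with BBr3 cleaves the four aryl methyl ethers, and if the benzylic C-2–O bond opens it re-closes to the same trans isomer because C-3 is never touched.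

## Compound list

1 | (R)-but-3-en-2-ol | C[C@@H](O)C=C | starting material
2 | 3,5-dibromophenol | Oc1cc(Br)cc(Br)c1 | starting material
3 | 1,3-dibromo-5-{[(2S)-but-3-en-2-yl]oxy}benzene | C[C@H](Oc1cc(Br)cc(Br)c1)C=C | intermediate
4 | 3,5-dimethoxystyrene (1-ethenyl-3,5-dimethoxybenzene) | C=Cc1cc(OC)cc(OC)c1 | starting material
5 | 1,3-dibromo-5-{[(2S,3E)-4-(3,5-dimethoxyphenyl)but-3-en-2-yl]oxy}benzene | C[C@H](Oc1cc(Br)cc(Br)c1)/C=C/c1cc(OC)cc(OC)c1 | intermediate
6 | (6S)-3,5-dibromo-6-[(1R,2E)-1-(3,5-dimethoxyphenyl)but-2-en-1-yl]cyclohexa-2,4-dien-1-one (ortho-dienone) | O=C1C=C(Br)C=C(Br)[C@H]1[C@@H](/C=C/C)c1cc(OC)cc(OC)c1 | intermediate (not isolated)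
7 | 3,5-dibromo-2-[(1S,2E)-1-(3,5-dimethoxyphenyl)but-2-en-1-yl]phenol | Oc1cc(Br)cc(Br)c1[C@@H](/C=C/C)c1cc(OC)cc(OC)c1 | intermediate
8 | 3,5-dibromo-2-[(S)-(3,5-dimethoxyphenyl)(5-methyl-1,2,4-trioxolan-3-yl)methyl]phenol (ozonide, ring stereocentres mixed) | Oc1cc(Br)cc(Br)c1[C@@H](C1OOC(C)O1)c1cc(OC)cc(OC)c1 | intermediate (not isolated)
9 | (2S)-2-(2,4-dibromo-6-hydroxyphenyl)-2-(3,5-dimethoxyphenyl)acetaldehyde (hydroxy aldehyde) | Oc1cc(Br)cc(Br)c1[C@@H](C=O)c1cc(OC)cc(OC)c1 | intermediate (not isolated)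
10 | (3S)-4,6-dibromo-3-(3,5-dimethoxyphenyl)-2,3-dihydro-1-benzofuran-2-ol (both C-2 epimers) | OC1Oc2cc(Br)cc(Br)c2[C@@H]1c1cc(OC)cc(OC)c1 | intermediate
11 | 4-methoxyphenylmagnesium bromide | COc1ccc([Mg]Br)cc1 | starting material
12 | 3,5-dibromo-2-[(1S)-1-(3,5-dimethoxyphenyl)-2-hydroxy-2-(4-methoxyphenyl)ethyl]phenol (diol, both carbinol epimers) | Oc1cc(Br)cc(Br)c1[C@@H](C(O)c1ccc(OC)cc1)c1cc(OC)cc(OC)c1 | intermediate (not isolated)
13 | (2S,3S)-4,6-dibromo-3-(3,5-dimethoxyphenyl)-2-(4-methoxyphenyl)-2,3-dihydro-1-benzofuran | COc1ccc([C@H]2Oc3cc(Br)cc(Br)c3[C@@H]2c2cc(OC)cc(OC)c2)cc1 | intermediate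
14 | (6-methoxy-1-benzofuran-2-yl)boronic acid | COc1ccc2cc(B(O)O)oc2c1 | starting material
15 | (2S,3S)-4-bromo-3-(3,5-dimethoxyphenyl)-6-(6-methoxy-1-benzofuran-2-yl)-2-(4-methoxyphenyl)-2,3-dihydro-1-benzofuran | COc1ccc([C@H]2Oc3cc(-c4cc5ccc(OC)cc5o4)cc(Br)c3[C@@H]2c2cc(OC)cc(OC)c2)cc1 | intermediate
16 | (2S,3S)-3-(3,5-dimethoxyphenyl)-6-(6-methoxy-1-benzofuran-2-yl)-2-(4-methoxyphenyl)-2,3-dihydro-1-benzofuran-4-ol | COc1ccc([C@H]2Oc3cc(-c4cc5ccc(OC)cc5o4)cc(O)c3[C@@H]2c2cc(OC)cc(OC)c2)cc1 | intermediate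
17 | 5-[(2S,3S)-4-hydroxy-6-(6-hydroxy-1-benzofuran-2-yl)-2-(4-hydroxyphenyl)-2,3-dihydro-1-benzofuran-3-yl]benzene-1,3-diol | Oc1ccc([C@H]2Oc3cc(-c4cc5ccc(O)cc5o4)cc(O)c3[C@@H]2c2cc(O)cc(O)c2)cc1 | target

## Step count and risks

Total step count: 8. Longest linear sequence: 8 steps (1 → 17); 2, 4, 11 and 14 are bought and enter at steps 1, 2, 5 and 6.

Step 3 (Claisen rearrangement). The risk is that a minor chair with axial methyl, or a boat, gives (Z)-alkene of the opposite configuration, and that the electron-poor ether needs a high temperature. The fallback sets out from 2 and comes back at 7. 1-Iodo-3,5-dimethoxybenzene is coupled with (S)-but-3-yn-2-ol (PdCl2(PPh3)2, CuI, Et3N) to give (2S)-4-(3,5-dimethoxyphenyl)but-3-yn-2-ol F1. Mitsunobu reaction of F1 with 2 (PPh3, DIAD) gives, by clean propargylic inversion, 1,3-dibromo-5-{[(2R)-4-(3,5-dimethoxyphenyl)but-3-yn-2-yl]oxy}benzene F2. Semi-hydrogenation (H2, Pd/CaCO3 poisoned with Pb(OAc)2, quinoline) gives 1,3-dibromo-5-{[(2R,3Z)-4-(3,5-dimethoxyphenyl)but-3-en-2-yl]oxy}benzene F3. Heating F3 as in step 3 gives 7 through (6R)-3,5-dibromo-6-[(1R,2E)-1-(3,5-dimethoxyphenyl)but-2-en-1-yl]cyclohexa-2,4-dien-1-one F4. In the (Z)-ether the chair with axial methyl is blocked by a 1,3-diaxial clash with the aryl group, so transfer is essentially complete, and the (R,Z)- and (S,E)-ethers converge on the same (S)-phenol.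

Step 6 (site-selective Suzuki coupling). The risk is coupling at C-4 or at both bromides. The fallback sets out from 7 and comes back at 15, doing the coupling one stage earlier, where the two bromides differ most. Compounds 7 and 14 (Pd(PPh3)4, K2CO3, dioxane/H2O) give 3-bromo-2-[(1S,2E)-1-(3,5-dimethoxyphenyl)but-2-en-1-yl]-5-(6-methoxy-1-benzofuran-2-yl)phenol F5, because the other bromide is buried next to the branched benzylic carbon. OsO4 (cat.), NaIO4 and 2,6-lutidine in dioxane/H2O (used because ozone would attack the benzofuran) cleave the propenyl group to (3S)-4-bromo-3-(3,5-dimethoxyphenyl)-6-(6-methoxy-1-benzofuran-2-yl)-2,3-dihydro-1-benzofuran-2-ol F6. Compound 11 and then CF3CO2H, as in step 5, give 15 through 3-bromo-2-[(1S)-1-(3,5-dimethoxyphenyl)-2-hydroxy-2-(4-methoxyphenyl)ethyl]-5-(6-methoxy-1-benzofuran-2-yl)phenol F7.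

Step 7 (hydroxylation of the hindered bromide). The risk is hydrodebromination or diaryl ether formation. The fallback sets out from 15 and comes back at 16. Miyaura borylation (B2pin2, PdCl2(dppf), KOAc, dioxane, 90 °C) gives 2-[(2S,3S)-3-(3,5-dimethoxyphenyl)-6-(6-methoxy-1-benzofuran-2-yl)-2-(4-methoxyphenyl)-2,3-dihydro-1-benzofuran-4-yl]-4,4,5,5-tetramethyl-1,3,2-dioxaborolane F8. Oxidation with NaBO3·4H2O (THF/H2O, rt) then gives 16.

## Further compounds

F1 | step 3 | (2S)-4-(3,5-dimethoxyphenyl)but-3-yn-2-ol | C[C@H](O)C#Cc1cc(OC)cc(OC)c1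
F2 | step 3 | 1,3-dibromo-5-{[(2R)-4-(3,5-dimethoxyphenyl)but-3-yn-2-yl]oxy}benzene | C[C@@H](Oc1cc(Br)cc(Br)c1)C#Cc1cc(OC)cc(OC)c1
F3 | step 3 | 1,3-dibromo-5-{[(2R,3Z)-4-(3,5-dimethoxyphenyl)but-3-en-2-yl]oxy}benzene | C[C@@H](Oc1cc(Br)cc(Br)c1)/C=C\c1cc(OC)cc(OC)c1
F4 | step 3 | (6R)-3,5-dibromo-6-[(1R,2E)-1-(3,5-dimethoxyphenyl)but-2-en-1-yl]cyclohexa-2,4-dien-1-one | O=C1C=C(Br)C=C(Br)[C@@H]1[C@@H](/C=C/C)c1cc(OC)cc(OC)c1
F5 | step 6 | 3-bromo-2-[(1S,2E)-1-(3,5-dimethoxyphenyl)but-2-en-1-yl]-5-(6-methoxy-1-benzofuran-2-yl)phenol | Oc1cc(-c2cc3ccc(OC)cc3o2)cc(Br)c1[C@@H](/C=C/C)c1cc(OC)cc(OC)c1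
F6 | step 6 | (3S)-4-bromo-3-(3,5-dimethoxyphenyl)-6-(6-methoxy-1-benzofuran-2-yl)-2,3-dihydro-1-benzofuran-2-ol | OC1Oc2cc(-c3cc4ccc(OC)cc4o3)cc(Br)c2[C@@H]1c1cc(OC)cc(OC)c1
F7 | step 6 | 3-bromo-2-[(1S)-1-(3,5-dimethoxyphenyl)-2-hydroxy-2-(4-methoxyphenyl)ethyl]-5-(6-methoxy-1-benzofuran-2-yl)phenol | Oc1cc(-c2cc3ccc(OC)cc3o2)cc(Br)c1[C@@H](C(O)c1ccc(OC)cc1)c1cc(OC)cc(OC)c1
F8 | step 7 | 2-[(2S,3S)-3-(3,5-dimethoxyphenyl)-6-(6-methoxy-1-benzofuran-2-yl)-2-(4-methoxyphenyl)-2,3-dihydro-1-benzofuran-4-yl]-4,4,5,5-tetramethyl-1,3,2-dioxaborolane | COc1ccc([C@H]2Oc3cc(-c4cc5ccc(OC)cc5o4)cc(B4OC(C)(C)C(C)(C)O4)c3[C@@H]2c2cc(OC)cc(OC)c2)cc1
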